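The quinone ring (C1 carbonyl between C2–CH3 and C6–chain; C3–H, C4 carbonyl, C5–H) is made last, from an acyclic (Z)-dienyl diazomethyl ketone that already carries the whole diol side chain. On irradiation a Wolff rearrangement moves the methyl-bearing dienyl carbon C2 onto the diazo carbon C3, and the dienylketene so formed closes by 6π-electrocyclisation between ketene carbon C4 and the terminal methylene C5, giving a 3-methyl-5-alkylphenol. The step exploits the 1,3,5-pattern of C4–O, C2–CH3 and C6–chain on the six-membered ring; the free para carbon C1 is oxidised afterwards. The diol comes from Sharpless epoxidation of nerol and a Payne rearrangement–opening.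

Key step: step 15

Numbering used: ring atoms C1–C6 as above; side chain C1′–C15′ counted from the ring, diol at C10′/C11′.
Remark: D-(−)-diethyl tartrate is taken to give the (2R,3S)-epoxide of nerol, the mirror image of the epoxide from the L-(+)-ester. Compound 11 is carried as a mixture of epimers at the sulfonyl-bearing carbon C9′, which becomes CH2 in step 9.

Step 1
Reactants: 1 nerol
Product: 2 [(2R,3S)-3-methyl-3-(4-methylpent-3-en-1-yl)oxiran-2-yl]methanol
Conditions: Ti(OiPr)4 (10 mol %), D-(−)-diethyl tartrate (12 mol %), t-BuOOH (2 equiv), 4 Å molecular sieves, CH2Cl2, −20 °C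
Reagents that add atoms: tert-butyl hydroperoxide, CC(C)(C)OO
Why: Sharpless asymmetric epoxidation acts only on the allylic-alcohol alkene (the C6=C7 alkene is untouched), and the D-(−)-tartrate/Ti(OiPr)4 catalyst should deliver oxygen to the face that gives the (2R,3S)-epoxide, whose C3 becomes C11′ (S) of the target.

Step 2
Reactants: 2 [(2R,3S)-3-methyl-3-(4-methylpent-3-en-1-yl)oxiran-2-yl]methanol
Product: 3 (2R,3S)-3,7-dimethyl-1-(phenylsulfanyl)oct-6-ene-2,3-diol
Conditions: PhSH (1.5 equiv, slow addition), 0.5 M NaOH (aq), t-BuOH, 75 °C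
Reagents that add atoms: thiophenol, Sc1ccccc1
Why: Payne rearrangement followed by thiolate opening: under base the C1 alkoxide opens the epoxide at C2 with inversion to give the terminal 1,2-epoxide with a free tertiary C3–OH, and thiolate then attacks the unhindered C1, so that C2 (future C10′) and C3 (future C11′) end with the threo arrangement of the target diol.

Step 3
Reactants: 3 (2R,3S)-3,7-dimethyl-1-(phenylsulfanyl)oct-6-ene-2,3-diol
Product: 4 (4R,5S)-2,2,5-trimethyl-5-(4-methylpent-3-en-1-yl)-4-[(phenylsulfanyl)methyl]-1,3-dioxolane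
Conditions: 2,2-dimethoxypropane (3 equiv), PPTS (5 mol %), CH2Cl2, 25 °C
Reagents that add atoms: 2,2-dimethoxypropane, COC(C)(C)OC
Why: acid-catalysed ketal exchange on the only 1,2-diol gives the dioxolane, which masks both hydroxyls through the base, hydride, acyl chloride and ketene chemistry that follows.

Step 4
Reactants: 4 (4R,5S)-2,2,5-trimethyl-5-(4-methylpent-3-en-1-yl)-4-[(phenylsulfanyl)methyl]-1,3-dioxolane
Product: 5 (4R,5S)-4-[(benzenesulfonyl)methyl]-2,2,5-trimethyl-5-(4-methylpent-3-en-1-yl)-1,3-dioxolane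
Conditions: (NH4)6Mo7O24·4H2O (10 mol %), 30% H2O2 (3 equiv), EtOH, 0 → 25 °C
Reagents that add atoms: hydrogen peroxide, OO
Why: peroxomolybdate oxidation of sulfide to sulfone is fast at sulfur and slow at the trisubstituted alkene, and the sulfone makes the C1 hydrogens (future C9′) acidic for the fragment coupling.

Step 5
Reactants: 6 geranyl bromide; 7 acetonitrile
Product: 8 (4E)-5,9-dimethyldeca-4,8-dienenitrile
Conditions: 7 (3 equiv), n-BuLi (2.8 equiv), THF, −78 °C; then 6, −78 → −20 °C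
Reagents that add atoms: none
Why: SN2 alkylation of lithioacetonitrile (formed from 7 and n-BuLi, used in excess to suppress double alkylation) by the primary allylic bromide adds the two carbons that become ring C6 and C1 without touching the (E)-alkene.

Step 6
Reactants: 8 (4E)-5,9-dimethyldeca-4,8-dienenitrile
Product: 9 (4E,8E)-10-hydroxy-5,9-dimethyldeca-4,8-dienenitrile
Conditions: SeO2 (10 mol %), t-BuOOH (3 equiv), salicylic acid (10 mol %), CH2Cl2, 25 °C
Reagents that add atoms: tert-butyl hydroperoxide, CC(C)(C)OO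
Why: SeO2-catalysed allylic oxidation (ene reaction then [2,3]-sigmatropic shift, t-BuOOH as terminal oxidant) takes the (E)-methyl of the terminal isopropylidene group in preference to the more hindered internal alkene, giving the (E)-allylic alcohol that becomes C8′.

Step 7
Reactants: 9 (4E,8E)-10-hydroxy-5,9-dimethyldeca-4,8-dienenitrile
Product: 10 (4E,8E)-10-bromo-5,9-dimethyldeca-4,8-dienenitrile
Conditions: CBr4 (1.2 equiv), PPh3 (1.25 equiv), CH2Cl2, 0 °C
Reagents that add atoms: carbon tetrabromide, BrC(Br)(Br)Br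
Why: Appel bromination converts the primary allylic alcohol into the bromide under neutral conditions that leave the nitrile and the alkene geometry alone.

Step 8
Reactants: 5 (4R,5S)-4-[(benzenesulfonyl)methyl]-2,2,5-trimethyl-5-(4-methylpent-3-en-1-yl)-1,3-dioxolane; 10 (4E,8E)-10-bromo-5,9-dimethyldeca-4,8-dienenitrile
Product: 11 (4E,8E)-11-(benzenesulfonyl)-5,9-dimethyl-11-[(4R,5S)-2,2,5-trimethyl-5-(4-methylpent-3-en-1-yl)-1,3-dioxolan-4-yl]undeca-4,8-dienenitrile (both C11 epimers)
Conditions: 5, n-BuLi (1.05 equiv), THF, −78 °C; then 10, −78 → −40 °C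
Reagents that add atoms: none
Why: alkylation of the α-sulfonyl carbanion of 5 by the reactive primary allylic bromide forms the C8′–C9′ bond at −78 °C, where β-elimination of the dioxolane oxygen and proton transfer from the nitrile are slow; the new sulfonyl-bearing centre is of no consequence.

Step 9
Reactants: 11 (4E,8E)-11-(benzenesulfonyl)-5,9-dimethyl-11-[(4R,5S)-2,2,5-trimethyl-5-(4-methylpent-3-en-1-yl)-1,3-dioxolan-4-yl]undeca-4,8-dienenitrile
Product: 12 (4E,8E)-5,9-dimethyl-11-[(4S,5S)-2,2,5-trimethyl-5-(4-methylpent-3-en-1-yl)-1,3-dioxolan-4-yl]undeca-4,8-dienenitrile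
Conditions: 6% Na(Hg) (4 equiv Na), Na2HPO4, MeOH/THF (3:1), −20 → 0 °C
Reagents that add atoms: none
Why: dissolving-metal reductive desulfonylation in buffered methanol replaces the non-allylic C–S bond by C–H (fast protonation of the carbanion by MeOH outruns Julia-type loss of the β-alkoxy group), and the nitrile and the isolated alkenes are inert to Na(Hg).

Step 10
Reactants: 12 (4E,8E)-5,9-dimethyl-11-[(4S,5S)-2,2,5-trimethyl-5-(4-methylpent-3-en-1-yl)-1,3-dioxolan-4-yl]undeca-4,8-dienenitrile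
Product: 13 (4E,8E)-5,9-dimethyl-11-[(4S,5S)-2,2,5-trimethyl-5-(4-methylpent-3-en-1-yl)-1,3-dioxolan-4-yl]undeca-4,8-dienal
Conditions: i-Bu2AlH (1.3 equiv), toluene, −78 °C; then aqueous potassium sodium tartrate (KNaC4H4O6), 25 °C
Reagents that add atoms: water, O
Why: i-Bu2AlH adds once to the nitrile to give an N-aluminated imine that is stable at −78 °C and is hydrolysed on work-up to the aldehyde (future ring C1), with the dioxolane unaffected by the neutral tartrate work-up.

Step 11
Reactants: 13 (4E,8E)-5,9-dimethyl-11-[(4S,5S)-2,2,5-trimethyl-5-(4-methylpent-3-en-1-yl)-1,3-dioxolan-4-yl]undeca-4,8-dienal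
Product: 14 (4E,8E)-5,9-dimethyl-2-methylidene-11-[(4S,5S)-2,2,5-trimethyl-5-(4-methylpent-3-en-1-yl)-1,3-dioxolan-4-yl]undeca-4,8-dienal
Conditions: 37% aqueous CH2O (1.2 equiv), pyrrolidine (10 mol %), propionic acid (10 mol %), i-PrOH, 45 °C
Reagents that add atoms: formaldehyde, C=O
Why: amine/acid-catalysed Mannich condensation with formaldehyde followed by elimination of the amine (α-methylenation) converts the α-CH2 into the 1,1-disubstituted alkene, which installs ring carbon C5 as the terminal methylene.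

Step 12
Reactants: 14 (4E,8E)-5,9-dimethyl-2-methylidene-11-[(4S,5S)-2,2,5-trimethyl-5-(4-methylpent-3-en-1-yl)-1,3-dioxolan-4-yl]undeca-4,8-dienal; 15 ethyl 2-[bis(2,2,2-trifluoroethoxy)phosphoryl]propanoate
Product: 16 ethyl (2Z,6E,10E)-2,7,11-trimethyl-4-methylidene-13-[(4S,5S)-2,2,5-trimethyl-5-(4-methylpent-3-en-1-yl)-1,3-dioxolan-4-yl]trideca-2,6,10-trienoate
Conditions: 15 (1.3 equiv), KN(SiMe3)2 (1.25 equiv), 18-crown-6 (3 equiv), THF, −78 °C; then 14
Reagents that add atoms: none
Why: Still–Gennari olefination: the electron-poor bis(trifluoroethyl) phosphonate with a dissociated potassium counter-ion gives kinetic (Z)-selectivity, placing the ester cis to C6 on the new trisubstituted C2=C1 alkene as the later ring closure requires.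

Step 13
Reactants: 16 ethyl (2Z,6E,10E)-2,7,11-trimethyl-4-methylidene-13-[(4S,5S)-2,2,5-trimethyl-5-(4-methylpent-3-en-1-yl)-1,3-dioxolan-4-yl]trideca-2,6,10-trienoate
Product: 17 (2Z,6E,10E)-2,7,11-trimethyl-4-methylidene-13-[(4S,5S)-2,2,5-trimethyl-5-(4-methylpent-3-en-1-yl)-1,3-dioxolan-4-yl]trideca-2,6,10-trienoic acid
Conditions: LiOH·H2O (5 equiv), THF/MeOH/H2O (3:1:1), 40 °C; then 1 M HCl to pH 4, 0 °C
Reagents that add atoms: lithium hydroxide, [Li+].[OH-]
Why: saponification of the hindered (Z)-ester with LiOH frees the carboxylic acid without a pathway for Z→E isomerisation, and the dioxolane survives the brief, cold acidification.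

Step 14
Reactants: 17 (2Z,6E,10E)-2,7,11-trimethyl-4-methylidene-13-[(4S,5S)-2,2,5-trimethyl-5-(4-methylpent-3-en-1-yl)-1,3-dioxolan-4-yl]trideca-2,6,10-trienoic acid
Product: 19 (3Z,7E,11E)-1-diazo-3,8,12-trimethyl-5-methylidene-14-[(4S,5S)-2,2,5-trimethyl-5-(4-methylpent-3-en-1-yl)-1,3-dioxolan-4-yl]tetradeca-3,7,11-trien-2-one, via acid chloride 18 (not isolated)
Conditions: 1-chloro-N,N,2-trimethylprop-1-en-1-amine (1.2 equiv), CH2Cl2, 0 → 25 °C; then CH2N2 (4 equiv), Et2O, 0 °C
Reagents that add atoms: diazomethane, C=[N+]=[N-]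
Why: the α-chloroenamine converts the acid into acid chloride 18 under neutral conditions (no HCl, no isomerisation), and acylation of diazomethane (a second equivalent takes up HCl) gives the diazomethyl ketone, dipolar cycloaddition to the α-methyl-substituted enone being slow at 0 °C (Arndt–Eistert-type diazoketone synthesis).

Step 15
Reactants: 19 (3Z,7E,11E)-1-diazo-3,8,12-trimethyl-5-methylidene-14-[(4S,5S)-2,2,5-trimethyl-5-(4-methylpent-3-en-1-yl)-1,3-dioxolan-4-yl]tetradeca-3,7,11-trien-2-one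
Product: 22 3-methyl-5-[(2E,6E)-3,7-dimethyl-9-((4S,5S)-2,2,5-trimethyl-5-(4-methylpent-3-en-1-yl)-1,3-dioxolan-4-yl)nona-2,6-dien-1-yl]phenol, via dienylketene 20 (not isolated), via cyclohexadienone 21 (not isolated)
Conditions: hν (300 nm, Pyrex), degassed ClCH2CH2Cl (0.01 M), 25 °C; then 80 °C, 2 h
Reagents that add atoms: none
Why: Photochemical Wolff rearrangement: loss of N2 from 19 with 1,2-shift of the dienyl carbon C2 from the carbonyl carbon C4 to the diazo carbon C3 makes the C2–C3 bond and gives dienylketene 20; only the dienyl group can migrate because the diazo carbon carries hydrogen. The (3Z)-geometry set in step 12 holds ketene carbon C4 next to the terminal methylene C5, so a thermal disrotatory 6π-electrocyclisation (six-membered ring, the only closure open to this triene) forms C4–C5 and gives cyclohexa-2,4-dienone 21, which enolises irreversibly to phenol 22. The closest known reaction type is the photochemical Danheiser benzannulation, whose vinylketene is made by the same Wolff rearrangement of an α,β-unsaturated diazoketone and whose last stage is the same dienylketene electrocyclisation. No stereocentre is created, since the sp3 methylene of 21 is lost on aromatisation, and the distant dioxolane centres are untouched. The step needs the ketene to cyclise faster than it is captured: dilute, anhydrous, non-nucleophilic solvent excludes intermolecular capture, the isolated trisubstituted alkenes do not absorb at 300 nm and are too far away for an intramolecular [2+2], and regiochemistry is not an issue because C4 can reach only C5.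

Step 16
Reactants: 22 3-methyl-5-[(2E,6E)-3,7-dimethyl-9-((4S,5S)-2,2,5-trimethyl-5-(4-methylpent-3-en-1-yl)-1,3-dioxolan-4-yl)nona-2,6-dien-1-yl]phenol
Product: 23 3-[(2E,6E,10S,11S)-10,11-dihydroxy-3,7,11,15-tetramethylhexadeca-2,6,14-trien-1-yl]-5-methylphenol
Conditions: AcOH/H2O/THF (3:1:1), 45 °C
Reagents that add atoms: none
Why: aqueous acetic acid hydrolyses the dioxolane to the free (10′S,11′S)-diol without touching the stereocentres, and because the chain is meta to the phenol oxygen no chroman can form.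

Step 17
Reactants: 23 3-[(2E,6E,10S,11S)-10,11-dihydroxy-3,7,11,15-tetramethylhexadeca-2,6,14-trien-1-yl]-5-methylphenol
Product: 24 2-[(2E,6E,10S,11S)-10,11-dihydroxy-3,7,11,15-tetramethylhexadeca-2,6,14-trien-1-yl]-6-methylcyclohexa-2,5-diene-1,4-dione (target)
Conditions: ON(SO3K)2 (2.5 equiv), aqueous KH2PO4 (0.06 M), acetone/H2O, 0 → 25 °C
Reagents that add atoms: potassium nitrosodisulfonate, [K+].[K+].[O-]S(=O)(=O)N([O])S(=O)(=O)[O-]
Why: Teuber oxidation: the nitroxide radical abstracts the phenolic hydrogen and a second equivalent couples at the free para carbon C1, loss of imidodisulfonate then giving the 1,4-benzoquinone, while the alkenes and the diol are inert to this one-electron oxidant.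

Compound list
1 | nerol, (2Z)-3,7-dimethylocta-2,6-dien-1-ol | CC(C)=CCC/C(C)=C\CO | starting material
2 | [(2R,3S)-3-methyl-3-(4-methylpent-3-en-1-yl)oxiran-2-yl]methanol | CC(C)=CCC[C@]1(C)O[C@@H]1CO | intermediate
3 | (2R,3S)-3,7-dimethyl-1-(phenylsulfanyl)oct-6-ene-2,3-diol | CC(C)=CCC[C@](C)(O)[C@@H](O)CSc1ccccc1 | intermediate
4 | (4R,5S)-2,2,5-trimethyl-5-(4-methylpent-3-en-1-yl)-4-[(phenylsulfanyl)methyl]-1,3-dioxolane | CC(C)=CCC[C@]1(C)OC(C)(C)O[C@H]1CSc1ccccc1 | intermediate
5 | (4R,5S)-4-[(benzenesulfonyl)methyl]-2,2,5-trimethyl-5-(4-methylpent-3-en-1-yl)-1,3-dioxolane | CC(C)=CCC[C@]1(C)OC(C)(C)O[C@H]1CS(=O)(=O)c1ccccc1 | intermediate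
6 | geranyl bromide, (2E)-1-bromo-3,7-dimethylocta-2,6-diene | CC(C)=CCC/C(C)=C/CBr | starting material
7 | acetonitrile | CC#N | starting material
8 | (4E)-5,9-dimethyldeca-4,8-dienenitrile | CC(C)=CCC/C(C)=C/CCC#N | intermediate
9 | (4E,8E)-10-hydroxy-5,9-dimethyldeca-4,8-dienenitrile | OC/C(C)=C/CC/C(C)=C/CCC#N | intermediate
10 | (4E,8E)-10-bromo-5,9-dimethyldeca-4,8-dienenitrile | BrC/C(C)=C/CC/C(C)=C/CCC#N | intermediate
11 | (4E,8E)-11-(benzenesulfonyl)-5,9-dimethyl-11-[(4R,5S)-2,2,5-trimethyl-5-(4-methylpent-3-en-1-yl)-1,3-dioxolan-4-yl]undeca-4,8-dienenitrile, both C11 epimers | CC(C)=CCC[C@]1(C)OC(C)(C)O[C@H]1C(C/C(C)=C/CC/C(C)=C/CCC#N)S(=O)(=O)c1ccccc1 | intermediate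
12 | (4E,8E)-5,9-dimethyl-11-[(4S,5S)-2,2,5-trimethyl-5-(4-methylpent-3-en-1-yl)-1,3-dioxolan-4-yl]undeca-4,8-dienenitrile | CC(C)=CCC[C@]1(C)OC(C)(C)O[C@H]1CC/C(C)=C/CC/C(C)=C/CCC#N | intermediate
13 | (4E,8E)-5,9-dimethyl-11-[(4S,5S)-2,2,5-trimethyl-5-(4-methylpent-3-en-1-yl)-1,3-dioxolan-4-yl]undeca-4,8-dienal | CC(C)=CCC[C@]1(C)OC(C)(C)O[C@H]1CC/C(C)=C/CC/C(C)=C/CCC=O | intermediate
14 | (4E,8E)-5,9-dimethyl-2-methylidene-11-[(4S,5S)-2,2,5-trimethyl-5-(4-methylpent-3-en-1-yl)-1,3-dioxolan-4-yl]undeca-4,8-dienal | CC(C)=CCC[C@]1(C)OC(C)(C)O[C@H]1CC/C(C)=C/CC/C(C)=C/CC(=C)C=O | intermediate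
15 | ethyl 2-[bis(2,2,2-trifluoroethoxy)phosphoryl]propanoate | CCOC(=O)C(C)P(=O)(OCC(F)(F)F)OCC(F)(F)F | starting material
16 | ethyl (2Z,6E,10E)-2,7,11-trimethyl-4-methylidene-13-[(4S,5S)-2,2,5-trimethyl-5-(4-methylpent-3-en-1-yl)-1,3-dioxolan-4-yl]trideca-2,6,10-trienoate | CC(C)=CCC[C@]1(C)OC(C)(C)O[C@H]1CC/C(C)=C/CC/C(C)=C/CC(=C)/C=C(/C)C(=O)OCC | intermediate
17 | (2Z,6E,10E)-2,7,11-trimethyl-4-methylidene-13-[(4S,5S)-2,2,5-trimethyl-5-(4-methylpent-3-en-1-yl)-1,3-dioxolan-4-yl]trideca-2,6,10-trienoic acid | CC(C)=CCC[C@]1(C)OC(C)(C)O[C@H]1CC/C(C)=C/CC/C(C)=C/CC(=C)/C=C(/C)C(=O)O | intermediate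
18 | (2Z,6E,10E)-2,7,11-trimethyl-4-methylidene-13-[(4S,5S)-2,2,5-trimethyl-5-(4-methylpent-3-en-1-yl)-1,3-dioxolan-4-yl]trideca-2,6,10-trienoyl chloride | CC(C)=CCC[C@]1(C)OC(C)(C)O[C@H]1CC/C(C)=C/CC/C(C)=C/CC(=C)/C=C(/C)C(Cl)=O | intermediate
19 | (3Z,7E,11E)-1-diazo-3,8,12-trimethyl-5-methylidene-14-[(4S,5S)-2,2,5-trimethyl-5-(4-methylpent-3-en-1-yl)-1,3-dioxolan-4-yl]tetradeca-3,7,11-trien-2-one | CC(C)=CCC[C@]1(C)OC(C)(C)O[C@H]1CC/C(C)=C/CC/C(C)=C/CC(=C)/C=C(/C)C(=O)C=[N+]=[N-] | intermediate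
20 | (3Z,7E,11E)-3,8,12-trimethyl-5-methylidene-14-[(4S,5S)-2,2,5-trimethyl-5-(4-methylpent-3-en-1-yl)-1,3-dioxolan-4-yl]tetradeca-1,3,7,11-tetraen-1-one (dienylketene) | CC(C)=CCC[C@]1(C)OC(C)(C)O[C@H]1CC/C(C)=C/CC/C(C)=C/CC(=C)/C=C(/C)C=C=O | intermediate
21 | 3-methyl-5-[(2E,6E)-3,7-dimethyl-9-((4S,5S)-2,2,5-trimethyl-5-(4-methylpent-3-en-1-yl)-1,3-dioxolan-4-yl)nona-2,6-dien-1-yl]cyclohexa-2,4-dien-1-one | CC(C)=CCC[C@]1(C)OC(C)(C)O[C@H]1CC/C(C)=C/CC/C(C)=C/CC1=CC(C)=CC(=O)C1 | intermediate
22 | 3-methyl-5-[(2E,6E)-3,7-dimethyl-9-((4S,5S)-2,2,5-trimethyl-5-(4-methylpent-3-en-1-yl)-1,3-dioxolan-4-yl)nona-2,6-dien-1-yl]phenol | CC(C)=CCC[C@]1(C)OC(C)(C)O[C@H]1CC/C(C)=C/CC/C(C)=C/Cc1cc(C)cc(O)c1 | intermediate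
23 | 3-[(2E,6E,10S,11S)-10,11-dihydroxy-3,7,11,15-tetramethylhexadeca-2,6,14-trien-1-yl]-5-methylphenol | CC(C)=CCC[C@](C)(O)[C@@H](O)CC/C(C)=C/CC/C(C)=C/Cc1cc(C)cc(O)c1 | intermediate
24 | 2-[(2E,6E,10S,11S)-10,11-dihydroxy-3,7,11,15-tetramethylhexadeca-2,6,14-trien-1-yl]-6-methylcyclohexa-2,5-diene-1,4-dione | CC(C)=CCC[C@](C)(O)[C@@H](O)CC/C(C)=C/CC/C(C)=C/CC1=CC(=O)C=C(C)C1=O | target

Total step count: 17. Longest linear sequence: 14 steps (steps 1–4, then 8–17, from nerol); the geranyl bromide branch (steps 5–7) joins at step 8.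

Steps most likely to fail

1. Step 15 (key step). The dienyl unit may lose its (3Z) geometry by photoisomerisation before nitrogen is lost, or the ketene may be captured before it closes, so that ring closure does not keep pace with ketene formation. The fallback separates the two bond formations and closes the ring thermally. It sets out from diazoketone 19: silver-benzoate-catalysed Wolff rearrangement (PhCO2Ag, Et3N, THF/H2O, Arndt–Eistert homologation) traps the ketene with water and should give the homologated 3,5-dienoic acid F1, in which the C2–C3 bond is made and the alkene geometry no longer matters. Heating in Ac2O with NaOAc (130 °C) should form the mixed anhydride, which equilibrates its C3=C4 geometry through the dienolate, loses acetic acid to the dienylketene and cyclises without light to the aryl acetate F2. K2CO3 in MeOH then returns the route at phenol 22.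

2. Step 11. Under amine catalysis the skipped diene (new C5=C6 alkene and C2′=C3′) may be drawn into conjugation through a dienamine, giving the 2-methyl-2,4-dienal instead of the 2-methylidene aldehyde. The fallback installs the methylene at the nitrile stage without iminium chemistry. It sets out from nitrile 12: LiN(i-Pr)2 (2.1 equiv) and ClP(O)(OEt)2 in THF at −78 °C should give the α-phosphononitrile F3; a Horner–Wadsworth–Emmons reaction with aqueous formaldehyde and K2CO3 should give the α-methylene nitrile F4; 1,2-reduction with i-Bu2AlH at −78 °C and hydrolytic work-up comes back to the route at enal 14.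

3. Step 9 (with step 8). The dioxolane oxygen β to the sulfonyl carbon may be expelled, either from the lithiated sulfone or from the reduced carbanion during desulfonylation (Julia-type alkene formation), which would destroy C10′. The fallback runs the coupling on the free diol, where the β-oxygen is a lithium or sodium alkoxide and cannot leave. It sets out from sulfide diol 3: oxidation ((NH4)6Mo7O24·4H2O, H2O2, EtOH) should give the dihydroxy sulfone F5; its trilithio derivative (n-BuLi, 3.1 equiv, THF/DMPU, −78 °C) is alkylated at carbon by bromide 10 to give the coupled dihydroxy sulfone F6; Na(Hg) in buffered methanol should then give the diol nitrile F7, and 2,2-dimethoxypropane/PPTS rejoins the route at nitrile 12.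

Further compounds
F1 | step 15 | (7E,11E)-3,8,12-trimethyl-5-methylidene-14-[(4S,5S)-2,2,5-trimethyl-5-(4-methylpent-3-en-1-yl)-1,3-dioxolan-4-yl]tetradeca-3,7,11-trienoic acid (3E/3Z mixture) | CC(C)=CCC[C@]1(C)OC(C)(C)O[C@H]1CC/C(C)=C/CC/C(C)=C/CC(=C)C=C(C)CC(=O)O
F2 | step 15 | 3-methyl-5-[(2E,6E)-3,7-dimethyl-9-((4S,5S)-2,2,5-trimethyl-5-(4-methylpent-3-en-1-yl)-1,3-dioxolan-4-yl)nona-2,6-dien-1-yl]phenyl acetate | CC(C)=CCC[C@]1(C)OC(C)(C)O[C@H]1CC/C(C)=C/CC/C(C)=C/Cc1cc(C)cc(OC(C)=O)c1
F3 | step 11 | diethyl {(3E,7E)-1-cyano-4,8-dimethyl-10-[(4S,5S)-2,2,5-trimethyl-5-(4-methylpent-3-en-1-yl)-1,3-dioxolan-4-yl]deca-3,7-dien-1-yl}phosphonate | CC(C)=CCC[C@]1(C)OC(C)(C)O[C@H]1CC/C(C)=C/CC/C(C)=C/CC(C#N)P(=O)(OCC)OCC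
F4 | step 11 | (4E,8E)-5,9-dimethyl-2-methylidene-11-[(4S,5S)-2,2,5-trimethyl-5-(4-methylpent-3-en-1-yl)-1,3-dioxolan-4-yl]undeca-4,8-dienenitrile | CC(C)=CCC[C@]1(C)OC(C)(C)O[C@H]1CC/C(C)=C/CC/C(C)=C/CC(=C)C#N
F5 | step 9 | (2R,3S)-1-(benzenesulfonyl)-3,7-dimethyloct-6-ene-2,3-diol | CC(C)=CCC[C@](C)(O)[C@@H](O)CS(=O)(=O)c1ccccc1
F6 | step 9 | (4E,8E,12R,13S)-11-(benzenesulfonyl)-12,13-dihydroxy-5,9,13,17-tetramethyloctadeca-4,8,16-trienenitrile (both C11 epimers) | CC(C)=CCC[C@](C)(O)[C@@H](O)C(C/C(C)=C/CC/C(C)=C/CCC#N)S(=O)(=O)c1ccccc1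
F7 | step 9 | (4E,8E,12S,13S)-12,13-dihydroxy-5,9,13,17-tetramethyloctadeca-4,8,16-trienenitrile | CC(C)=CCC[C@](C)(O)[C@@H](O)CC/C(C)=C/CC/C(C)=C/CCC#N
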